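The ring atoms are labelled C1 (C=O), C2 (allyl), C3, C4 (quaternary, OMe), C5 (OMe), C6. The chain is C8 (CHMe) and C7 (CHOAc). The route exploits the path O7–C7–C8–C4–C5, which folds into a γ-lactone ring with C5 as carbonyl and C4 as enolate carbon. The six-membered ring is cut at C3–C4 and C5–C6. In one flask the enolate of a cis-4-methyl-5-aryl-3-methoxybutyrolactone displaces tosylate from C3 of (Z)-3-(tosyloxymethylene)hex-5-en-2-one. The methyl ketone enolate (C6) then acylates on C5. This closes the carbocycle, sets C4 under control of the lactone and frees O7.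

Key step: step 8

Remarks on the chemistry
- Configuration: the target reads as 4R,7R,8R. C7/C8 are syn, which maps onto a 4,5-cis lactone. Entry of C3 on the lactone face anti to methyl and aryl gives 4R. The structures are therefore consistent and no stereodescriptor had to be corrected.
- Acceptor design: a methoxy group at C3 trans to the acetyl group would be a weak point.
  - It deactivates C3 towards conjugate attack.
  - It leaves slowly, so the alkene geometry drifts to the enone with C4 trans to C1, which cannot cyclise.
  - Once the ketone is enolised, no alkoxide can re-add to repair this.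
  - The acceptor therefore carries a good nucleofuge (tosylate) cis to the acetyl group. The carbon skeleton is unchanged.
- Acceptor supply: base-mediated formylation of hex-5-en-2-one cannot be relied on to choose the C2 methylene over the C6 methyl group. The 2-allyl-3-oxobutanal skeleton is therefore built regiospecifically by a Claisen rearrangement.
- Assumption: the lactone is carried as a mixture of C4 epimers, because enolisation erases this centre.

Step 1
Reactants: 1 veratraldehyde (3,4-dimethoxybenzaldehyde); 2 (Z)-crotylboronic acid pinacol ester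
Product: 4 (1R,2S)-1-(3,4-dimethoxyphenyl)-2-methylbut-3-en-1-ol, via O-boryl ether 3 (not isolated)
Conditions: (R)-TRIP [(R)-3,3'-bis(2,4,6-triisopropylphenyl)-1,1'-binaphthyl-2,2'-diyl hydrogen phosphate] (5 mol %), 4 Å MS, toluene, −30 °C; aqueous work-up
Reagents that add atoms: none
Why: Chiral-phosphoric-acid-catalysed crotylboration through a closed chair transition state, in which the Z-boronate geometry becomes the syn C7/C8 relationship and the (R)-acid, hydrogen-bonded to a boronate oxygen and to the formyl hydrogen, should send the crotyl group to the Re face of the aromatic aldehyde (7R).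

Step 2
Reactants: 4 (1R,2S)-1-(3,4-dimethoxyphenyl)-2-methylbut-3-en-1-ol
Product: 5 (1R,2R)-1-(3,4-dimethoxyphenyl)-2-methylbutane-1,3,4-triol (both C3 epimers)
Conditions: OsO4 (2 mol %), NMO, acetone/H2O, rt
Reagents that add atoms: N-methylmorpholine N-oxide, C[N+]1([O-])CCOCC1; water, O
Why: Catalytic OsO4/NMO syn-dihydroxylation of the only alkene, whose new carbinol (the later C4) may form as an epimer mixture without harm because that carbon becomes planar in step 8.

Step 3
Reactants: 5 (1R,2R)-1-(3,4-dimethoxyphenyl)-2-methylbutane-1,3,4-triol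
Product: 7 (4S,5R)-5-(3,4-dimethoxyphenyl)-3-hydroxy-4-methyldihydrofuran-2(3H)-one (4,5-cis; both C3 epimers), via lactol 6 (not isolated)
Conditions: TEMPO (20 mol %), PhI(OAc)2 (2.5 equiv), CH2Cl2, rt
Reagents that add atoms: none
Why: Nitroxyl-catalysed oxidative lactonisation, in which the oxoammonium ion takes the unhindered primary C5 alcohol first, the aldehyde is caught by the C7 hydroxyl as the five-membered lactol and this is oxidised on to the lactone with C7 and C8 untouched.

Step 4
Reactants: 7 (4S,5R)-5-(3,4-dimethoxyphenyl)-3-hydroxy-4-methyldihydrofuran-2(3H)-one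
Product: 8 (4R,5R)-5-(3,4-dimethoxyphenyl)-3-methoxy-4-methyldihydrofuran-2(3H)-one (4,5-cis; both C3 epimers)
Conditions: MeI, Ag2O, 4 Å MS, CH2Cl2, rt, dark
Reagents that add atoms: iodomethane, CI
Why: Purdie methylation etherifies the α-hydroxy lactone under essentially neutral conditions, so the lactone is not opened and C7/C8 are not touched (the C4 descriptor of the ring changes by priority only).

Step 5
Reactants: 9 but-3-yn-2-one; 10 allyl alcohol
Product: 11 (E)-4-(allyloxy)but-3-en-2-one
Conditions: DABCO (10 mol %), CH2Cl2, 0 °C to rt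
Reagents that add atoms: none
Why: Amine-catalysed oxa-Michael addition of an alcohol to a terminal ynone, which should give the E-β-alkoxy enone.

Step 6
Reactants: 11 (E)-4-(allyloxy)but-3-en-2-one
Product: 12 (Z)-3-(hydroxymethylene)hex-5-en-2-one (chelated enol of 2-acetylpent-4-enal)
Conditions: toluene, BHT (cat.), sealed tube, 180 °C
Reagents that add atoms: none
Why: Thermal Claisen rearrangement of the allyl vinyl ether places the allyl group on C2 and nowhere else, turns the ether carbon into the formyl carbon C3, and is pulled forward by the hydrogen-bonded enol of the product.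

Step 7
Reactants: 12 (Z)-3-(hydroxymethylene)hex-5-en-2-one
Product: 13 (Z)-2-acetylpenta-1,4-dien-1-yl 4-methylbenzenesulfonate [(Z)-3-(tosyloxymethylene)hex-5-en-2-one]
Conditions: TsCl, N-methylimidazole, LiOH, CH2Cl2, 0 °C
Reagents that add atoms: 4-methylbenzenesulfonyl chloride, Cc1ccc(cc1)S(=O)(=O)Cl
Why: Chelation-controlled enol sulfonylation, in which the lithium chelate holds both oxygens on the same side of C2=C3 and the N-sulfonylimidazolium salt formed in the flask attacks the unhindered formyl-derived oxygen, so the tosyloxy group should end up cis to the acetyl group.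

Step 8
Reactants: 8 (4R,5R)-5-(3,4-dimethoxyphenyl)-3-methoxy-4-methyldihydrofuran-2(3H)-one; 13 (Z)-2-acetylpenta-1,4-dien-1-yl 4-methylbenzenesulfonate
Product: 16 (4R)-6-allyl-4-[(1R,2R)-1-(3,4-dimethoxyphenyl)-1-hydroxypropan-2-yl]-4-methoxycyclohex-5-ene-1,3-dione, via lithium enolate 14 (not isolated), via Z-enone lactone 15 (not isolated)
Conditions: 8, LiN(SiMe3)2 (1.05 equiv), THF, −78 °C; 13, −78 to −30 °C; LiN(SiMe3)2 (2.2 equiv), −78 to 0 °C; cold 0.5 M HCl to pH 4
Reagents that add atoms: none
Why: The base turns both C4 epimers of 8 into the single planar enolate 14, which adds through C4 to C3 of 13 and expels tosylate (nucleophilic vinylic substitution by addition–elimination) to give 15; fresh base then forms the kinetic C6 enolate of the methyl ketone, which attacks the lactone carbonyl C5, and collapse of the tetrahedral intermediate breaks C5–O7 and leaves the stabilised diketonate of 16. The closest known reaction types are the consecutive Michael–Claisen synthesis of cyclohexane-1,3-diones from enones and ester enolates and the Hauser–Kraus annulation, in which a lactone enolate adds to an acceptor and the new enolate acylates on the lactone carbonyl. The carbocycle C1–C6 closes in a 6-(enolendo)-exo-trig Dieckmann-type acylation. C4 is the only new stereocentre and is controlled by the lactone ring, whose cis C8 methyl and C7 aryl groups shield one face so that C3 enters from the other, which corresponds to 4R. The step needs C4 cis to C1 across C2=C3, and this is secured by the Z geometry of 13 together with the good nucleofuge (short-lived adduct enolate, least-motion loss of tosylate with retention, lithium bridging O1 and O5). Attack at the ketone carbonyl is reversible for this fully substituted enolate and cannot drain away by Grob-type fragmentation because tosylate is syn, not anti, to the C1–C2 bond, whereas loss of tosylate makes attack at C3 irreversible.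

Step 9
Reactants: 16 (4R)-6-allyl-4-[(1R,2R)-1-(3,4-dimethoxyphenyl)-1-hydroxypropan-2-yl]-4-methoxycyclohex-5-ene-1,3-dione (used crude)
Product: 18 (1R,2R)-2-[(1R)-3-allyl-1-methoxy-4,6-dioxocyclohex-2-en-1-yl]-1-(3,4-dimethoxyphenyl)propyl acetate, via enol acetate 17 (not isolated)
Conditions: Ac2O, pyridine, CH2Cl2, 0 °C to rt; then MeOH, rt
Reagents that add atoms: acetic anhydride, CC(=O)OC(C)=O
Why: Standard O-acylation esterifies the C7 alcohol and also the acidic enol, but the vinylogous anhydride 17 is a far better acyl donor than the alkyl acetate and is cleaved selectively by methanol, while DMAP is left out to avoid O-to-C acyl migration to C6 and early capping of O7 prevents its cyclisation onto C5.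

Step 10
Reactants: 18 (1R,2R)-2-[(1R)-3-allyl-1-methoxy-4,6-dioxocyclohex-2-en-1-yl]-1-(3,4-dimethoxyphenyl)propyl acetate
Product: 19 (1R,2R)-2-[(1R)-3-allyl-1,6-dimethoxy-4-oxocyclohexa-2,5-dien-1-yl]-1-(3,4-dimethoxyphenyl)propyl acetate (target)
Conditions: Me3SiCHN2, toluene/MeOH 4:1, 0 °C
Reagents that add atoms: (trimethylsilyl)diazomethane, C[Si](C)(C)C=[N+]=[N-]
Why: O-Methylation of a vinylogous acid by a diazoalkane (methanol releases diazomethane in the flask) gives only O-alkylation under neutral conditions that spare the benzylic acetate, the C4 ether and the skipped diene, and O5 should be favoured because the C5 enol belongs to the more stable cross-conjugated 2,5-dienone tautomer, any C1 enol ether being removed by chromatography.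

Compound list
1 | veratraldehyde (3,4-dimethoxybenzaldehyde) | COc1ccc(C=O)cc1OC | starting material
2 | (Z)-crotylboronic acid pinacol ester | C/C=C\CB1OC(C)(C)C(C)(C)O1 | starting material
3 | 2-{[(1R,2S)-1-(3,4-dimethoxyphenyl)-2-methylbut-3-en-1-yl]oxy}-4,4,5,5-tetramethyl-1,3,2-dioxaborolane | C=C[C@H](C)[C@@H](OB1OC(C)(C)C(C)(C)O1)c2ccc(OC)c(OC)c2 | intermediate
4 | (1R,2S)-1-(3,4-dimethoxyphenyl)-2-methylbut-3-en-1-ol (syn) | C=C[C@H](C)[C@@H](O)c1ccc(OC)c(OC)c1 | intermediate
5 | (1R,2R)-1-(3,4-dimethoxyphenyl)-2-methylbutane-1,3,4-triol (both C3 epimers) | OCC(O)[C@H](C)[C@@H](O)c1ccc(OC)c(OC)c1 | intermediate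
6 | 4,5-cis-5-(3,4-dimethoxyphenyl)-4-methyltetrahydrofuran-2,3-diol (5R; lactol, C2 and C3 epimers) | OC1[C@H](C)[C@@H](OC1O)c2ccc(OC)c(OC)c2 | intermediate
7 | (4S,5R)-5-(3,4-dimethoxyphenyl)-3-hydroxy-4-methyldihydrofuran-2(3H)-one (4,5-cis, C3 epimers) | OC1[C@H](C)[C@@H](OC1=O)c2ccc(OC)c(OC)c2 | intermediate
8 | (4R,5R)-5-(3,4-dimethoxyphenyl)-3-methoxy-4-methyldihydrofuran-2(3H)-one (4,5-cis, C3 epimers) | COC1[C@H](C)[C@@H](OC1=O)c2ccc(OC)c(OC)c2 | intermediate
9 | but-3-yn-2-one | C#CC(C)=O | starting material
10 | allyl alcohol | C=CCO | starting material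
11 | (E)-4-(allyloxy)but-3-en-2-one | C=CCO/C=C/C(C)=O | intermediate
12 | (Z)-3-(hydroxymethylene)hex-5-en-2-one (enol of 2-acetylpent-4-enal) | CC(=O)/C(CC=C)=C\O | intermediate
13 | (Z)-2-acetylpenta-1,4-dien-1-yl 4-methylbenzenesulfonate | CC(=O)/C(CC=C)=C\OS(=O)(=O)c1ccc(C)cc1 | intermediate
14 | lithium (4R,5R)-5-(3,4-dimethoxyphenyl)-3-methoxy-4-methyl-4,5-dihydrofuran-2-olate | [Li+].COC1=C([O-])O[C@@H](c2ccc(OC)c(OC)c2)[C@H]1C | intermediate
15 | (3R,4R,5R)-3-[(1Z)-2-acetylpenta-1,4-dien-1-yl]-5-(3,4-dimethoxyphenyl)-3-methoxy-4-methyldihydrofuran-2(3H)-one | CC(=O)/C(CC=C)=C\[C@@]1(OC)[C@H](C)[C@@H](OC1=O)c2ccc(OC)c(OC)c2 | intermediate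
16 | (4R)-6-allyl-4-[(1R,2R)-1-(3,4-dimethoxyphenyl)-1-hydroxypropan-2-yl]-4-methoxycyclohex-5-ene-1,3-dione | C=CCC1=C[C@@](OC)([C@H](C)[C@@H](O)c2ccc(OC)c(OC)c2)C(=O)CC1=O | intermediate
17 | (1R,2R)-2-[(1R)-6-acetoxy-3-allyl-1-methoxy-4-oxocyclohexa-2,5-dien-1-yl]-1-(3,4-dimethoxyphenyl)propyl acetate (drawn as the 2,5-dienone enol acetate) | C=CCC1=C[C@@](OC)([C@H](C)[C@@H](OC(C)=O)c2ccc(OC)c(OC)c2)C(OC(C)=O)=CC1=O | intermediate
18 | (1R,2R)-2-[(1R)-3-allyl-1-methoxy-4,6-dioxocyclohex-2-en-1-yl]-1-(3,4-dimethoxyphenyl)propyl acetate | C=CCC1=C[C@@](OC)([C@H](C)[C@@H](OC(C)=O)c2ccc(OC)c(OC)c2)C(=O)CC1=O | intermediate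
19 | (1R,2R)-2-[(1R)-3-allyl-1,6-dimethoxy-4-oxocyclohexa-2,5-dien-1-yl]-1-(3,4-dimethoxyphenyl)propyl acetate | C=CCC1=C[C@@](OC)([C@H](C)[C@@H](OC(C)=O)c2ccc(OC)c(OC)c2)C(OC)=CC1=O | target

Total steps: 10 (lactone arm 4, acceptor arm 3, union 1, end game 2). Longest linear sequence: 7 (steps 1, 2, 3, 4, 8, 9, 10).

Steps most likely to fail

1. Step 8.
- What may go wrong:
  - The enolate may act as a base towards the acetyl group of the acceptor.
  - It may attack the ketone carbonyl or sulfur instead of C3.
  - The alkene geometry may be lost during the substitution, so the ring cannot close.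
- Fallback: it sets out from 8 and 12 and comes back at 16. The C3–C4 bond is made under Lewis-acid conditions, and the ring is closed before the C2=C3 double bond exists. Neither enolate basicity nor alkene geometry then matters, and the tosylate is not needed.
  - Compound 8 is converted (LiN(SiMe3)2, Me3SiCl, THF, −78 °C) into the silyl ketene acetal F1.
  - Compound 12 is acetalised (HC(OMe)3, MeOH, cat. pyridinium 4-methylbenzenesulfonate) to 3-(dimethoxymethyl)hex-5-en-2-one F2.
  - A Mukaiyama aldol-type coupling of the two (cat. Me3SiOTf, CH2Cl2, −78 °C), again anti to the methyl and aryl groups, should give the β-methoxy ketone lactone F3.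
  - Kinetic enolisation of its methyl ketone with excess LiN(SiMe3)2 should bring about the same Dieckmann acylation to the 5-methoxy dione F4.
  - F4 loses methanol by E1cB on warming and gives 16.

2. Step 10.
- What may go wrong: poor discrimination between the two enol oxygens O5 and O1 of the ambident vinylogous acid.
- Fallback: it sets out from 18, or from the unseparated enol ether mixture, and comes back at 19. Kinetic alkylation is replaced by thermodynamic enol etherification (HC(OMe)3, MeOH, cat. pyridinium 4-methylbenzenesulfonate, rt). Both enol ethers interconvert through a common dimethoxy cation, and the mixture should settle on the cross-conjugated 2,5-dienone, which is generally lower in energy than a linearly conjugated 2,4-dienone. The acid is kept weak because the veratryl-type acetate ionises easily. No new compound is made.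

3. Step 3.
- What may go wrong: glycol cleavage between C4 and C5 by the iodane, or oxidation at the benzylic carbinol, may compete with oxidation of the primary alcohol.
- Fallback: it sets out from 4 and comes back at 7, and the vicinal diol is avoided altogether.
  - Hydroboration–oxidation (9-BBN, THF; NaOH, H2O2) gives the 1,4-diol F5.
  - TEMPO/PhI(OAc)2 lactonisation gives the α-unsubstituted cis-lactone F6.
  - Enolate hydroxylation (LiN(SiMe3)2, 2-(phenylsulfonyl)-3-phenyloxaziridine, THF, −78 °C) installs the C4 oxygen and gives 7.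

Further compounds
F1 | step 8 | {[(4R,5R)-5-(3,4-dimethoxyphenyl)-3-methoxy-4-methyl-4,5-dihydrofuran-2-yl]oxy}trimethylsilane | COC1=C(O[Si](C)(C)C)O[C@@H](c2ccc(OC)c(OC)c2)[C@H]1C
F2 | step 8 | 3-(dimethoxymethyl)hex-5-en-2-one | C=CCC(C(OC)OC)C(C)=O
F3 | step 8 | (3S,4R,5R)-3-(2-acetyl-1-methoxypent-4-en-1-yl)-5-(3,4-dimethoxyphenyl)-3-methoxy-4-methyldihydrofuran-2(3H)-one (side-chain centres unassigned; same spatial arrangement at the quaternary carbon as in 15) | CC(=O)C(CC=C)C(OC)[C@@]1(OC)[C@H](C)[C@@H](OC1=O)c2ccc(OC)c(OC)c2
F4 | step 8 | (4S)-6-allyl-4-[(1R,2R)-1-(3,4-dimethoxyphenyl)-1-hydroxypropan-2-yl]-4,5-dimethoxycyclohexane-1,3-dione (C5 and C6 unassigned; same spatial arrangement at C4 as in 16) | C=CCC1C(OC)[C@@](OC)([C@H](C)[C@@H](O)c2ccc(OC)c(OC)c2)C(=O)CC1=O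
F0 | step 10 | none | none
F5 | step 3 | (1R,2S)-1-(3,4-dimethoxyphenyl)-2-methylbutane-1,4-diol | OCC[C@H](C)[C@@H](O)c1ccc(OC)c(OC)c1
F6 | step 3 | (4S,5R)-5-(3,4-dimethoxyphenyl)-4-methyldihydrofuran-2(3H)-one (4,5-cis) | C1[C@H](C)[C@@H](OC1=O)c2ccc(OC)c(OC)c2
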